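**Assumption:** the SMILES encodes C-8a (the ring-fusion carbon bearing the methyl group) as R; racemic compounds are written without a stereo tag at that carbon.

## Retrosynthetic overview

1. Ester C–O bond: target ⇒ vanillic acid + the (8aR) allylic alcohol (Mitsunobu).
2. The ring CH2 next to the isopropyl-bearing carbon ⇒ carbinol ⇒ ketone; that carbonyl is the CO of a Pauson–Khand reaction.
3. Bicyclic enone ⇒ acyclic (E)-dienynol: one intramolecular Pauson–Khand reaction closes the cyclopentenone and the cycloheptene together and creates the quaternary C-8a as the racemate. The enantiomers are parted one step later by catalyst-controlled CBS reduction and separation of the resulting diastereomers.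
4. Dienynol ⇒ enynol + homopropargyl Grignard reagent by hydroxyl-directed anti-carbomagnesiation, which fixes the olefin geometry the seven-membered ring needs.
5. Enynol ⇐ propargyl alcohol + methallyl chloride; Grignard reagent ⇐ 3-methylbut-1-yne + oxirane.

## Route

**Step 1**
Reactants: 1 3-methylbut-1-yne; 2 oxirane
Product: 4 5-methylhex-3-yn-1-ol, via lithium 3-methylbut-1-yn-1-ide 3 (not isolated)
Conditions: n-BuLi, THF, −78 °C; then 2, DMPU, −78 °C → rt; H2O
Reagents that add atoms: none
Why: Acetylide alkylation, in which the lithium acetylide opens the unhindered epoxide by SN2 to give the homopropargylic alcohol, with no stereocenter involved.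

**Step 2**
Reactants: 4 5-methylhex-3-yn-1-ol
Product: 5 1-bromo-5-methylhex-3-yne
Conditions: PBr3, pyridine (cat.), Et2O, 0 °C → rt
Reagents that add atoms: phosphorus tribromide, BrP(Br)Br
Why: SN2 bromination of a primary alcohol through its phosphite ester, the internal alkyne being inert.

**Step 3**
Reactants: 6 prop-2-yn-1-ol; 7 3-chloro-2-methylprop-1-ene
Product: 8 5-methylhex-5-en-2-yn-1-ol
Conditions: CuI (10 mol%), NaI (10 mol%), K2CO3, DMF, rt
Reagents that add atoms: none
Why: Copper(I)-catalysed allylation of a terminal alkyne through its copper acetylide gives the skipped enyne, and because the methallyl unit is symmetric SN2 and SN2' attack give the same product.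

**Step 4**
Reactants: 5 1-bromo-5-methylhex-3-yne; 8 5-methylhex-5-en-2-yn-1-ol
Product: 11 (2E)-5-methyl-2-(5-methylhex-3-yn-1-yl)hexa-2,5-dien-1-ol, via bromido(5-methylhex-3-yn-1-yl)magnesium 9 (not isolated), via 2,5-dihydro-1,2-oxamagnesole chelate 10 (not isolated)
Conditions: Mg, THF, rt (2.5 equiv of 9); then 8, CuI (10 mol%), THF/Et2O, −20 °C → rt; H2O
Reagents that add atoms: none
Why: Copper-catalysed hydroxyl-directed anti-carbomagnesiation of a propargylic alcohol (Duboudin–Jousseaume reaction), in which the alkoxide holds magnesium on C-3 in a five-membered chelate so the alkyl group enters C-2 anti to it, and protonolysis therefore leaves the homopropargyl chain cis to the methallyl group as the later seven-membered ring requires.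

**Step 5**
Reactants: 11 (2E)-5-methyl-2-(5-methylhex-3-yn-1-yl)hexa-2,5-dien-1-ol
Product: 13 (8aRS)-6-(hydroxymethyl)-8a-methyl-3-(propan-2-yl)-4,5,8,8a-tetrahydroazulen-2(1H)-one, via hexacarbonyldicobalt alkyne complex 12 (not isolated)
Conditions: Co2(CO)8 (1.1 equiv), CH2Cl2, rt, 1 h; then NMO·H2O (8 equiv), 4 Å MS, CH2Cl2 (0.005 M), 0 °C → rt
Reagents that add atoms: dicobalt octacarbonyl (delivers CO), O=C=[Co](=C=O)(=C=O)(=C=O)[Co](=C=O)(=C=O)(=C=O)=C=O
Why: Proposed new method: an intramolecular Pauson–Khand [2+2+1] reaction of a 1,8-enyne, in which the alkyne–Co2(CO)6 complex inserts the tethered 1,1-disubstituted alkene and then CO so that the cyclopentenone and the cycloheptene close in the same operation, the cis-trisubstituted olefin in the tether holding the two reacting ends on the same side just as the ortho-disubstituted arene does in the known Pauson–Khand closures of arene-bridged 1,8-enynes to cyclopentenone-fused seven-membered rings (the closest known reaction type, together with N-oxide-promoted Pauson–Khand reactions of 2-methylallyl enynes that give angular-methyl quaternary centres); the quaternary C-8a is created here without facial bias and so as the racemate.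

**Step 6**
Reactants: 13 (8aRS)-6-(hydroxymethyl)-8a-methyl-3-(propan-2-yl)-4,5,8,8a-tetrahydroazulen-2(1H)-one
Product: 14 (2R,8aS)-6-(hydroxymethyl)-8a-methyl-3-(propan-2-yl)-1,2,4,5,8,8a-hexahydroazulen-2-ol
Conditions: (S)-2-methyl-CBS-oxazaborolidine (0.2 equiv), catecholborane (2.5 equiv), toluene, −78 °C; MeOH, aq. NaOH; SiO2 separation of the two diastereomers
Reagents that add atoms: none
Why: Corey–Bakshi–Shibata reduction under catalyst control, in which the (S)-oxazaborolidine treats the 2-isopropyl-substituted alkenyl side of the ketone as the large group and gives the (2R) carbinol from both enantiomers of 13, so that the enantiomers become the separable diastereomers (2R,8aS) and (2R,8aR) and isolation of the former (at most 50%) fixes the absolute configuration at C-8a.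

**Step 7**
Reactants: 14 (2R,8aS)-6-(hydroxymethyl)-8a-methyl-3-(propan-2-yl)-1,2,4,5,8,8a-hexahydroazulen-2-ol
Product: 15 [(8aR)-8a-methyl-3-(propan-2-yl)-1,2,4,5,8,8a-hexahydroazulen-6-yl]methanol
Conditions: Et3SiH (3 equiv), TFA (5 equiv), CH2Cl2, −40 °C; K2CO3, MeOH work-up
Reagents that add atoms: none
Why: Ionic deoxygenation (Kursanov–Parnes ionic hydrogenation), in which TFA ionises only the secondary alcohol that is allylic to the tetrasubstituted alkene and Et3SiH delivers hydride to the unhindered secondary terminus C-2 of the allyl cation, restoring the tetrasubstituted C3=C3a alkene while the primary allylic alcohol does not ionise at −40 °C and C-8a is untouched (its descriptor changes from S to R only because the CIP priorities change).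

**Step 8**
Reactants: 15 [(8aR)-8a-methyl-3-(propan-2-yl)-1,2,4,5,8,8a-hexahydroazulen-6-yl]methanol; 16 4-hydroxy-3-methoxybenzoic acid (vanillic acid)
Product: 17 [(8aR)-8a-methyl-3-(propan-2-yl)-1,2,4,5,8,8a-hexahydroazulen-6-yl]methyl 4-hydroxy-3-methoxybenzoate
Conditions: PPh3, DIAD, THF, 0 °C → rt
Reagents that add atoms: none
Why: Mitsunobu esterification, in which the carboxylic acid (pKa about 4.5) rather than the phenol (pKa about 10) protonates the betaine and its carboxylate displaces the primary allylic alkoxyphosphonium, as in the known chemoselective Mitsunobu esterification of phenolic acids, with no stereocenter involved.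

## Compound list

1 | 3-methylbut-1-yne | C#CC(C)C | starting material
2 | oxirane | C1CO1 | starting material
3 | lithium 3-methylbut-1-yn-1-ide | [Li+].[C-]#CC(C)C | intermediate (not isolated)
4 | 5-methylhex-3-yn-1-ol | OCCC#CC(C)C | intermediate
5 | 1-bromo-5-methylhex-3-yne | BrCCC#CC(C)C | intermediate
6 | prop-2-yn-1-ol | OCC#C | starting material
7 | 3-chloro-2-methylprop-1-ene | ClCC(C)=C | starting material
8 | 5-methylhex-5-en-2-yn-1-ol | OCC#CCC(C)=C | intermediate
9 | bromido(5-methylhex-3-yn-1-yl)magnesium | CC(C)C#CCC[Mg]Br | intermediate (not isolated)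
10 | 4-(5-methylhex-3-yn-1-yl)-3-(2-methylprop-2-en-1-yl)-2,5-dihydro-1,2-oxamagnesole | C=C(C)CC1=C(CCC#CC(C)C)CO[Mg]1 | intermediate (not isolated)
11 | (2E)-5-methyl-2-(5-methylhex-3-yn-1-yl)hexa-2,5-dien-1-ol | OC/C(=C/CC(C)=C)CCC#CC(C)C | intermediate
12 | hexacarbonyldicobalt complex of the alkyne of 11 (C2Co2 tetrahedrane) | CC(C)C12[Co]3(=C=O)(=C=O)(=C=O)[Co]1(=C=O)(=C=O)(=C=O)C23CC/C(CO)=C\CC(C)=C | intermediate (not isolated)
13 | (8aRS)-6-(hydroxymethyl)-8a-methyl-3-(propan-2-yl)-4,5,8,8a-tetrahydroazulen-2(1H)-one (racemate) | OCC1=CCC2(C)CC(=O)C(C(C)C)=C2CC1 | intermediate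
14 | (2R,8aS)-6-(hydroxymethyl)-8a-methyl-3-(propan-2-yl)-1,2,4,5,8,8a-hexahydroazulen-2-ol | OCC1=CC[C@@]2(C)C[C@@H](O)C(C(C)C)=C2CC1 | intermediate
15 | [(8aR)-8a-methyl-3-(propan-2-yl)-1,2,4,5,8,8a-hexahydroazulen-6-yl]methanol | OCC1=CC[C@@]2(C)CCC(C(C)C)=C2CC1 | intermediate
16 | 4-hydroxy-3-methoxybenzoic acid | COc1cc(C(=O)O)ccc1O | starting material
17 | [(8aR)-8a-methyl-3-(propan-2-yl)-1,2,4,5,8,8a-hexahydroazulen-6-yl]methyl 4-hydroxy-3-methoxybenzoate | COc1cc(C(=O)OCC2=CC[C@@]3(C)CCC(C(C)C)=C3CC2)ccc1O | target

## Step count and risks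

Total step count: 8. Longest linear sequence: 7 (steps 1, 2, 4, 5, 6, 7, 8).

The three steps most likely to fail:

**Step 5 (seven-membered ring and quaternary centre in one Pauson–Khand closure).** If the cobalt-mediated closure fails, the fallback sets out from 11 and uses a nickel(0)-promoted enyne–isocyanide [2+2+1] cyclisation (Ni(cod)2, PBu3, 2,6-dimethylphenyl isocyanide, DMF, 50 °C). Oxidative cyclisation to a nickelacyclopentene, isocyanide insertion and reductive elimination close the same two rings in one operation without CO loss from a metal cluster. The product is the racemic imine {2-[(2,6-dimethylphenyl)imino]-8a-methyl-3-(propan-2-yl)-1,2,4,5,8,8a-hexahydroazulen-6-yl}methanol F1, and its hydrolysis (aq. oxalic acid, THF) comes back to the route at 13.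

**Step 6 (parting of the enantiomers).** This fails if catalyst control is incomplete for one enantiomer, which lowers the ee of 14, or if the two diols do not separate. The fallback sets out from 13 and resolves the ketone itself. The lithium salt of (S)-N,S-dimethyl-S-phenylsulfoximine (2.2 equiv, THF, −78 °C) adds to the carbonyl, and the adducts of the two ketone enantiomers are diastereomers that are separated by chromatography. The adduct of the (8aS) ketone, (8aS)-6-(hydroxymethyl)-8a-methyl-2-{[(S)-N-methyl-S-phenylsulfonimidoyl]methyl}-3-(propan-2-yl)-1,2,4,5,8,8a-hexahydroazulen-2-ol F4, is heated (toluene, 110 °C) and releases the enantiopure ketone (8aS)-6-(hydroxymethyl)-8a-methyl-3-(propan-2-yl)-4,5,8,8a-tetrahydroazulen-2(1H)-one F5. Luche reduction (NaBH4, CeCl3·7H2O, MeOH, −40 °C) then comes back to the route at 14. It is formed together with its C-2 epimer (2S,8aS)-6-(hydroxymethyl)-8a-methyl-3-(propan-2-yl)-1,2,4,5,8,8a-hexahydroazulen-2-ol F6, which step 7 converts into the same 15.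

**Step 4 (carbomagnesiation with a functionalised primary alkyl Grignard reagent).** If yield or regioselectivity is poor, the fallback sets out from 8. Hydroxyl-directed anti-hydroalumination (LiAlH4, AlCl3 60:1, THF) and iodinolysis (I2, −78 °C) give (2Z)-2-iodo-5-methylhexa-2,5-dien-1-ol F2. Zinc insertion into 5 (Zn dust, LiCl, THF) gives bromido(5-methylhex-3-yn-1-yl)zinc F3. Negishi coupling of F2 with F3 (Pd(dppf)Cl2, THF, 50 °C) proceeds with retention of olefin geometry and comes back to the route at 11.

## Further compounds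

F1 | step 5 | {2-[(2,6-dimethylphenyl)imino]-8a-methyl-3-(propan-2-yl)-1,2,4,5,8,8a-hexahydroazulen-6-yl}methanol (racemate) | OCC1=CCC2(C)CC(=Nc3c(C)cccc3C)C(C(C)C)=C2CC1
F4 | step 6 | (8aS)-6-(hydroxymethyl)-8a-methyl-2-{[(S)-N-methyl-S-phenylsulfonimidoyl]methyl}-3-(propan-2-yl)-1,2,4,5,8,8a-hexahydroazulen-2-ol (C-2 configuration not assigned) | OCC1=CC[C@@]2(C)CC(O)(C[S@@](=O)(=NC)c3ccccc3)C(C(C)C)=C2CC1
F5 | step 6 | (8aS)-6-(hydroxymethyl)-8a-methyl-3-(propan-2-yl)-4,5,8,8a-tetrahydroazulen-2(1H)-one | OCC1=CC[C@@]2(C)CC(=O)C(C(C)C)=C2CC1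
F6 | step 6 | (2S,8aS)-6-(hydroxymethyl)-8a-methyl-3-(propan-2-yl)-1,2,4,5,8,8a-hexahydroazulen-2-ol | OCC1=CC[C@@]2(C)C[C@H](O)C(C(C)C)=C2CC1
F2 | step 4 | (2Z)-2-iodo-5-methylhexa-2,5-dien-1-ol | OC/C(I)=C/CC(C)=C
F3 | step 4 | bromido(5-methylhex-3-yn-1-yl)zinc | CC(C)C#CCC[Zn]Br
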